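(The numbers in the tables are calculated with made-up constants, noise included.)

The beta run carried more protic impurity than the epsilon run, yet at 6.00 h their targets stand at 12.5% and 11.3%. That gap is 1.2 percentage points against a scatter of 0.5 points per reading, too thin to build a trend on, so you can pool the two runs for the new flask.

common to all: solid substrate 0.10 M

| flask | partner | protic impurity | remark | time |
|---|---|---|---|---|
| epsilon | 0.20 M | 0.050 M | run made earlier |  |
| beta | 0.20 M | 0.075 M | run made earlier |  |
| flask | 0.200 M | 0.100 M |  | 8.0 h |

- epsilon (time / h: target / %, solid product / %): 0.500: 1.5, 0; 0.833: 3.9, 0.4; 1.33: 4.2, 0; 2.50: 6.6, 0.4; 4.00: 8.0, 0; 6.00: 11.3, 0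
- beta (time / h: target / %, solid product / %): 0.417: 2.4, 0; 1.33: 3.6, 0; 2.50: 6.8, 0; 4.00: 8.3, 0; 5.00: 11.1, 0.1; 6.00: 12.5, 0

(scatter of a reading: 0.5 percentage points)

- target and solid product together at 8.0 h, in percent of the solid substrate charged
- concentration of dissolved substrate in solution at 8.0 h, in percent of saturation

- target is meant together with its solid product
- solid, in amounts per volume of the solution: solid substrate, solid product
- at the start none of the solid substrate is in solution
- dissolved substrate means what is dissolved; the solid is not counted in it

Solid product stays at or below 0.4%, inside the scatter, so the target reading stands for y.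

Now reckon with f, the fraction of the charge not yet target, and not with the fraction made. At 6.00 h, −ln(f)/t is 0.0200 /h in the epsilon run and 0.0223 /h in the beta run. Their mean, 0.0211 /h, is κ, the average rate at which f shrinks from the start.

The ladder runs from the earliest readings to the longest time. The beta run already shows 2.4% of target at 0.417 h, so you see no lag in these readings. Next, the same reckoning at 1.33 h gives a mean of 0.0299 /h, faster than κ at 6.00 h. Last comes the half-life of f, 32.8 h, long against 8.0 h.

So your reckoning for the flask at 8.0 h leaves f at 84.5% and gives y of 15.5%, leaning high because κ has been falling. The runs hold no reading of dissolved substrate, so you give no figure for it.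

The forecast says 16% and 80%, since “the solution should stay near saturation”.

The flask gives 14.8%, with dissolved substrate at 0.417% of saturation. Its own κ is 0.0201 /h, just under the 0.0211 /h from the runs.

    solid substrate ⇌ dissolved substrate, rate k1*(cs1 - [dissolved substrate]) while solid is left; crystals form when [dissolved substrate] > cs1 (solubility = 0.0560 M, k = 2.80 × 10⁻⁵ /s)
    dissolved substrate + partner → target (k = 0.0430 /M/s)
    solid product ⇌ target, rate k3*(cs3 - [target]) while solid is left; crystals form when [target] > cs3 (solubility = 43.0 mM, k = 4.10 × 10⁻⁴ /s)
    target ⇌ isomer of the product (K = 2.50, k = 2.30 × 10⁻⁴ /s)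
    solid substrate + protic impurity → quenched substrate (k = 2.20 × 10⁻⁴ /M/s)
    solid substrate + target → side product (k = 3.40 × 10⁻⁴ /M/s)

The neighbour is this same flask read at 2.0 h. With κ of 0.0211 /h your reckoning gives 4.14%, but the neighbour holds 5.83%, which is 1.7 points more, a gap larger than the scatter of a reading. Turned round, its fraction left gives a κ of 0.0300 /h, close to the 0.0299 /h from the early readings of the runs, against 0.0201 /h for the flask at 8.0 h.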